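**Retrosynthetic overview**

1. The target is cut back to bisketal 9 (the bis(dimethyl ketal) of 3-hexadecyl-2,5-dimethoxy-1,4-benzoquinone): aqueous acid unmasks both carbonyls and hydrolyses only the hindered C2 vinylogous ester.
2. 9 is cut at the chain bond C5'–C6' (chain carbons counted from ring carbon C3) into two plain carboxylic acids, lauric acid 7 and 6-arylhexanoic acid 6, joined by a mixed Kolbe electrolysis. The same cell first takes the arene to the quinone bisketal.
3. Enabling features: C5' and C6' are unbranched, heteroatom-free CH2 carbons five and six atoms from the ring, so both halves are unstabilised primary radicals. The six-membered carbocycle carries oxygen on C1, C2, C4 and C5, so its tetramethyl ether is a p-dimethoxyarene that a Pt anode in methanol converts to the bisketal well below the Kolbe potential.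
4. 6 comes from Grignard carboxylation of chloride 4, made by ortho-lithiation of 1,2,4,5-tetramethoxybenzene and alkylation with 1-bromo-5-chloropentane.
5. No ring is formed: the only ring is bought as the arene, dearomatised anodically in step 3 and released as the quinone in step 4.

Key step: step 3

Remark: the target has no stereocentre. Ring atoms are numbered C1(=O), C2(OH), C3(chain), C4(=O), C5(OMe), C6(H). 1,2,4,5-Tetramethoxybenzene is taken as a catalogue compound.

**Step 1**
Reactants: 1 1,2,4,5-tetramethoxybenzene; 2 1-bromo-5-chloropentane
Product: 4 1-(5-chloropentyl)-2,3,5,6-tetramethoxybenzene, via (2,3,5,6-tetramethoxyphenyl)lithium 3 (not isolated)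
Conditions: n-BuLi (1.05 equiv), THF, 0 °C → rt; then 2 (1.5 equiv), DMPU, −78 °C → rt
Reagents that add atoms: none
Why: Directed ortho-lithiation at the ring C–H flanked by two methoxy groups, then SN2 alkylation of the aryllithium at the bromide end of 2 (bromide is the far better leaving group, so the chloride end should stay intact).

**Step 2**
Reactants: 4 1-(5-chloropentyl)-2,3,5,6-tetramethoxybenzene
Product: 6 6-(2,3,5,6-tetramethoxyphenyl)hexanoic acid, via [5-(2,3,5,6-tetramethoxyphenyl)pentyl]magnesium chloride 5 (not isolated)
Conditions: Mg (I2, cat. BrCH2CH2Br), THF, reflux; then CO2 (dry ice), −78 °C → rt; aq. HCl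
Reagents that add atoms: carbon dioxide, O=C=O
Why: Grignard formation from the primary chloride and carboxylation with CO2 install the carboxyl carbon that the Kolbe step later expels; aryl methyl ethers are inert to the organomagnesium.

**Step 3**
Reactants: 6 6-(2,3,5,6-tetramethoxyphenyl)hexanoic acid; 7 dodecanoic acid (lauric acid)
Product: 9 1-hexadecyl-2,3,3,5,6,6-hexamethoxycyclohexa-1,4-diene, via sodium 6-(2,3,3,5,6,6-hexamethoxycyclohexa-1,4-dien-1-yl)hexanoate 8 (not isolated)
Conditions: (i) NaOMe (2 equiv), dry MeOH, Pt anode/Pt cathode, undivided cell, 0 °C, ca. 15 mA cm⁻², ca. 2.5 F mol⁻¹; (ii) add 7 (8 equiv), same cell, 20–30 °C, ca. 0.3 A cm⁻², until the electrolyte turns basic; chromatography on Et3N-deactivated silica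
Reagents that add atoms: methanol, CO
Why: Proposed new method: two classical anodic reactions are run back to back in one cell, a sequence not yet shown in tandem or with an acid that carries a quinone bisketal; the closest known types are the anodic 1,4-dimethoxylation of alkyl-polymethoxybenzenes to quinone bisketals in basic methanol and the mixed Kolbe electrolysis of two unbranched alkanoic acids at smooth platinum. In stage (i) the arene of 6 (as its carboxylate) should be oxidised near 1 V, far below the Kolbe threshold, to its radical cation, methoxide adds at an oxygen-bearing ring carbon, and a second electron transfer with methoxide capture at the para carbon gives bisketal 8 (the two para pairs are mirror images, so one constitution results). In stage (ii) the added lauric acid buffers the cell into the Kolbe regime (about one fifth neutralised), the carboxylates of 8 and 7 each lose one electron and CO2 at the carboxylate-covered anode, and the 5-substituted pentyl and undecyl radicals combine to form the C5'–C6' bond. No ring is closed and no stereocentre is made. The step needs cross- over homo-coupling, secured by the eightfold excess of cheap 7 (docosane, the hydrocarbon from that excess, is non-polar and easily removed), and radical coupling over cation formation, secured by both radicals being primary, unbranched and free of α- or β-heteroatoms. It also needs the ring to survive, secured by doing the unavoidable ring oxidation first: after stage (i) the ring is no longer an electron-rich arene, its two enol-ether C=C bonds carry electron-withdrawing ketal carbons, and the radical site lies five CH2 groups away, so 6-exo attack on the tetrasubstituted ring C=C bond should not compete with coupling in the dense radical layer at high current density.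

**Step 4**
Reactants: 9 1-hexadecyl-2,3,3,5,6,6-hexamethoxycyclohexa-1,4-diene
Product: 11 3-hexadecyl-2-hydroxy-5-methoxy-1,4-benzoquinone, via 3-hexadecyl-2,5-dimethoxy-1,4-benzoquinone 10 (not isolated)
Conditions: 70% aq. HClO4, THF, 0 °C → rt
Reagents that add atoms: water, O
Why: Acid-catalysed hydrolysis of both dimethyl ketals should give quinone 10, and the same acid then hydrolyses only the C2 vinylogous ester by addition–elimination of water, a known selective mono-demethylation of 3-alkyl-2,5-dimethoxybenzoquinones in which the C2 methoxy, twisted out of conjugation by the flanking chain, is lost and the in-plane C5 methoxy stays.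

**Compound list**

1 | 1,2,4,5-tetramethoxybenzene | COc1cc(OC)c(OC)cc1OC | starting material
2 | 1-bromo-5-chloropentane | ClCCCCCBr | starting material
3 | (2,3,5,6-tetramethoxyphenyl)lithium | [Li]c1c(OC)c(OC)cc(OC)c1OC | intermediate
4 | 1-(5-chloropentyl)-2,3,5,6-tetramethoxybenzene | ClCCCCCc1c(OC)c(OC)cc(OC)c1OC | intermediate
5 | [5-(2,3,5,6-tetramethoxyphenyl)pentyl]magnesium chloride | Cl[Mg]CCCCCc1c(OC)c(OC)cc(OC)c1OC | intermediate
6 | 6-(2,3,5,6-tetramethoxyphenyl)hexanoic acid | OC(=O)CCCCCc1c(OC)c(OC)cc(OC)c1OC | intermediate
7 | dodecanoic acid (lauric acid) | CCCCCCCCCCCC(=O)O | starting material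
8 | sodium 6-(2,3,3,5,6,6-hexamethoxycyclohexa-1,4-dien-1-yl)hexanoate | [Na+].[O-]C(=O)CCCCCC1=C(OC)C(OC)(OC)C=C(OC)C1(OC)OC | intermediate
9 | 1-hexadecyl-2,3,3,5,6,6-hexamethoxycyclohexa-1,4-diene | CCCCCCCCCCCCCCCCC1=C(OC)C(OC)(OC)C=C(OC)C1(OC)OC | intermediate
10 | 3-hexadecyl-2,5-dimethoxy-1,4-benzoquinone | CCCCCCCCCCCCCCCCC1=C(OC)C(=O)C=C(OC)C1=O | intermediate
11 | 3-hexadecyl-2-hydroxy-5-methoxy-1,4-benzoquinone | CCCCCCCCCCCCCCCCC1=C(O)C(=O)C=C(OC)C1=O | target

**Step count and risks**

Total steps: 4. Longest linear sequence: 4 (1 → 4 → 6 → 9 → 11).

Steps most likely to fail: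

Step 3. The bisketal ring may be over-oxidised at its enol-ether double bonds once the anode reaches the Kolbe potential, or the anode may passivate so that current goes into solvent oxidation and cation-derived products. The fallback makes the same C5'–C6' bond by polar organometallic chemistry. It sets out from chloride 4, which is converted into Grignard reagent 5 as in step 2 and coupled with 1-bromoundecane under copper catalysis (cat. Li2CuCl4, THF, −10 °C → rt, a Kochi-type sp3–sp3 coupling) to give 1-hexadecyl-2,3,5,6-tetramethoxybenzene F1. Anodic methoxylation of F1 on its own (NaOMe, MeOH, Pt, 0 °C), with no Kolbe stage, comes back to the route at 9.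

Step 4. Regiocontrol of the vinylogous ester hydrolysis may be lost, with water attacking C5 or both methoxy-bearing carbons, or the hydroxyquinone may degrade in the strong acid. The fallback sets out from 9. Mild ketal hydrolysis (aq. oxalic acid, THF) gives isolated 10. Both vinylogous esters are then saponified (aq. NaOH, EtOH, then H3O+) to 3-hexadecyl-2,5-dihydroxy-1,4-benzoquinone F2. Acid-catalysed vinylogous Fischer esterification (MeOH, cat. H2SO4, rt) should methylate only the unhindered C5 hydroxyl, whose carbon is flanked by C6–H, and comes back at 11.

Step 1. The SN2 alkylation of the doubly ortho-flanked aryllithium may be slow, so that elimination of the dihalide, proton return to 1 or a second arylation at the chloride end take over. The fallback sets out from 1 and replaces the SN2 step by a fast carbonyl addition. The same lithiation is quenched with DMF to give 2,3,5,6-tetramethoxybenzaldehyde F3. Wittig olefination with the ylide from (4-carboxybutyl)triphenylphosphonium bromide (KOtBu, 2 equiv, THF) gives (Z)-6-(2,3,5,6-tetramethoxyphenyl)hex-5-enoic acid F4 (alkene geometry is irrelevant). Hydrogenation (H2, Pd/C, EtOAc) comes back at 6, bypassing 4 and step 2.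

**Further compounds**

F1 | step 3 | 1-hexadecyl-2,3,5,6-tetramethoxybenzene | CCCCCCCCCCCCCCCCc1c(OC)c(OC)cc(OC)c1OC
F2 | step 4 | 3-hexadecyl-2,5-dihydroxy-1,4-benzoquinone | CCCCCCCCCCCCCCCCC1=C(O)C(=O)C=C(O)C1=O
F3 | step 1 | 2,3,5,6-tetramethoxybenzaldehyde | O=Cc1c(OC)c(OC)cc(OC)c1OC
F4 | step 1 | (Z)-6-(2,3,5,6-tetramethoxyphenyl)hex-5-enoic acid | OC(=O)CCC/C=C\c1c(OC)c(OC)cc(OC)c1OC
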